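## The problem

The target 9 is a 1H-isochromene (C1H2, O2, C3, C4, C4a to C8a) with methoxy groups at C6 and C7 and a 2,4-dimethoxybenzoyl group at C3, so that C3=C4 is at once an enol ether, the α,β-bond of an aryl ketone and a styrene. It has no stereocentre, so the task is one of connectivity and oxidation level: the pyran must be closed with C1 as a methylene, C4 as a methine and C3 at the level of a ketone-bearing enol ether. Stereocentres appear only in the penultimate compound 8 (C3 and C4), and neither has to control the other because both are erased when the double bond is formed. The fragile groups are the enol ether (hydrated by aqueous acid), the C1 methylene (benzylic and α to oxygen, hence open to autoxidation and hydride abstraction) and the aryl methyl ethers, of which the one ortho to the ketone is easily cleaved by boron or aluminium halides. Strong Lewis acids, oxidants and prolonged aqueous acid are therefore excluded late in the route. The feature that invites the key step is that C3, with its aroyl group, is a single carbon lodged between O2 and C4, formally an acylcarbene carbon. Excising it contracts the pyran to a phthalan in which C4 is bonded to O2; if C4 carries the alkoxy leaving group that is needed anyway to unveil C3=C4, that phthalan is a cyclic acetal, the substrate class that rearranges through oxonium ylides. Because the two methoxy groups of ring A are symmetry-related in the phthalan, it does not matter which benzylic carbon becomes the acetal.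

## Retrosynthesis

**9 to 8.** The C3=C4 π bond is traced back to a C3–H and a C4–O bond, that is, 9 is the product of β-elimination of an alcohol from the β-alkoxy ketone 8. The neighbouring choices are dehydration of a C4 alcohol, which would require a separate aldol ring closure, and dehydrogenation of an isochroman, whose oxidant would attack C1 first. The alkoxy group in 8 costs nothing because the key step delivers it at C4. The forward reaction only has to be a mild base-promoted elimination that tolerates the enol ether it creates; both diastereomers of 8 converge.

**8 to 3 and 5.** Both bonds to C3 inside the ring, O2–C3 and C3–C4, are cut, which removes one carbon together with the whole aroyl side chain. What is left is the five-membered acetal 3, and the excised carbon becomes the diazo carbon of 5. Cutting only C3–C4 (aldol logic) or only O2–C3 (etherification logic) leaves an open-chain precursor that must first be assembled over several steps, whereas the double cut gives two pieces of similar size, each one or two steps from a catalogue compound. The forward reaction must capture the carbene at the ring oxygen of 3 and migrate the acetal carbon. To bias the first choice the acetal alkoxy group is isopropoxy: a methoxy group at this position would leave the exocyclic and the ring oxygen about equally accessible, and the isopropyl group is lost in the last step in any case.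

**3 to 2 to 1.** The exocyclic C1–O bond of the acetal is cut to the lactol 2, and 2 is the half-reduced form of the commercial lactone 1. The forward steps are a low-temperature hydride reduction that stops at the lactol and an acid-catalysed exchange with the alcohol. The symmetry of the dimethoxy pattern removes any question of which carbonyl or benzylic position is addressed.

**5 to 4.** The bond between the carbonyl carbon and the diazo carbon is cut, giving the commercial aroyl chloride 4 and a one-carbon diazo nucleophile. The forward reaction is a single acylation.

## Roads not taken

Alternative 1: The cut goes through ring A at C4a–C8a and C7–C8, so ring A and the pyran would be formed together from the furan–alkyne A1, a Z enol ether enone carrying a 4-methoxyfuran-2-yl group and a propargyl ether. On heating, the furan adds across the tethered terminal alkyne and the oxanorbornadiene opens in the same pot to the C7 phenol A2; O-methylation then gives 9.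
- Merits: the key step is intramolecular, its regiochemistry is fixed by the tether, the oxygen bridge can open in only one aromatising sense, and the Z geometry required in A1 is the thermodynamic outcome of an aldol condensation.
- Weak points: the furan is deactivated as a diene by conjugation with the enone, and the dienophile is an unactivated alkyne, so high temperatures would be imposed on an acid- and heat-sensitive 3-alkoxyfuran. The 4-methoxyfuran aldehyde needed for A1 is itself a multi-step compound, and a methylation is added at the end.
- Comparison: this road builds more complexity in one step and has no selectivity question comparable to the choice between two acetal oxygens, which is a real advantage. Against that, the chosen plan does not construct a benzene ring that can be bought with the correct substituents, and it reaches 9 in five steps from two catalogue compounds.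

Alternative 2: The cut is at C8a–C1 and C4a–C4, a formal insertion of a symmetric dimethoxy aryne into the C2–C3 bond of oxetan-3-one A4. The aryne would be released by fluoride from the silyl triflate A3. The potassium enolate of A4 adds to it, the aryl anion closes onto the ketone, and the benzocyclobutenoxide fragments to 6,7-dimethoxyisochroman-4-one A5.
- Merits: the symmetric aryne poses no regiochemical problem, strain release drives the reaction, and the bicyclic skeleton appears in one step.
- Weak points: A5 has no substituent at C3 and has C4 at the ketone level. C-acylation would give the β-diketone A6, and the C4 oxygen would then have to be removed in the presence of a second, electronically similar aryl ketone. The enolate of A4 is strained and prone to self-condensation, and A3 itself takes about three steps to make.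
- Comparison: this road avoids diazo chemistry and any oxygen-selectivity issue, and A5 is a robust intermediate. The chosen plan installs C3 with its aroyl group and C4 with its leaving group in a single operation, with nothing to correct afterwards.

Alternative 3: The cut is in ring C at C1'–C2' and C5'–C6'. The trioxygenated diene A8 would add to the terminal ynone A7, and the adduct would aromatise by loss of methanol and desilylation to the 2-hydroxy-4-methoxyphenyl ketone A9; methylation of the chelated phenol gives 9.
- Merits: the regiochemistry is reliably dictated by the polarisation of the diene, the conditions are mild, and no diazoketone with an ortho-methoxy group is involved, so intramolecular interception of a carbene cannot arise. In that respect it is safer than the chosen plan.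
- Weak points: A7 already contains the complete isochromene enol ether ketone, so the bicyclic problem is only moved, and ynone construction is added to it. The enol ether enone of A7 is a second, if weaker, 2π partner. Ring C is available ready-made as the aroyl chloride.
- Comparison: the chosen plan answers with convergence, joining two bought aromatic rings through the one carbon that lies between them.

Key step: step 4

Assumption: compounds 1 and 4 are taken as catalogue chemicals, and the key-step intermediates 6 and 7 are drawn without the metal although they are probably rhodium-associated.

## Route

Step 1
Reactants: 1 5,6-dimethoxyisobenzofuran-1(3H)-one (5,6-dimethoxyphthalide)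
Product: 2 5,6-dimethoxy-1,3-dihydroisobenzofuran-1-ol (racemic lactol)
Conditions: iBu2AlH (1.1 equiv), CH2Cl2, −78 °C; aqueous Rochelle salt work-up
Reagents that add atoms: none
Why: Partial reduction of a lactone to the lactol with diisobutylaluminium hydride; the tetrahedral aluminium lactolate is stable at −78 °C and collapses only on work-up, which should prevent over-reduction to the diol.

Step 2
Reactants: 2 5,6-dimethoxy-1,3-dihydroisobenzofuran-1-ol
Product: 3 5,6-dimethoxy-1-(propan-2-yloxy)-1,3-dihydroisobenzofuran (racemic)
Conditions: i-PrOH (solvent), pyridinium p-toluenesulfonate (cat.), 4 Å molecular sieves, rt; Et3N quench, chromatography on Et3N-deactivated silica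
Reagents that add atoms: propan-2-ol, CC(C)O
Why: Acid-catalysed lactol-to-acetal exchange (Fischer-type glycosidation) through the benzylic oxocarbenium ion, which the para-methoxy group stabilises; the weak acid and the basic quench should keep the acetal from ionising further toward the isobenzofuran.

Step 3
Reactants: 4 2,4-dimethoxybenzoyl chloride
Product: 5 2-diazo-1-(2,4-dimethoxyphenyl)ethan-1-one
Conditions: Me3SiCHN2 (2 equiv, 2 M in hexanes), THF–MeCN (1:1), 0 °C to rt; concentration
Reagents that add atoms: trimethylsilyldiazomethane, C[Si](C)(C)C=[N+]=[N-]
Why: C-Acylation of a diazoalkane by an acid chloride (first stage of the Arndt–Eistert sequence in its trimethylsilyldiazomethane form); the chloride released removes the silyl group, so the diazoketone should form without free HCl.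

Step 4
Reactants: 3 5,6-dimethoxy-1-(propan-2-yloxy)-1,3-dihydroisobenzofuran (3 equiv), 5 2-diazo-1-(2,4-dimethoxyphenyl)ethan-1-one
Product: 8 (2,4-dimethoxyphenyl)[6,7-dimethoxy-4-(propan-2-yloxy)-3,4-dihydro-1H-isochromen-3-yl]methanone (racemic cis/trans mixture), via ring-oxygen oxonium ylide 6 (not isolated), via oxocarbenium enolate zwitterion 7 (not isolated)
Conditions: Rh2(OAc)4 (2 mol %), CH2Cl2, 40 °C, 5 added by syringe pump over 6 h to 3 and the catalyst; excess 3 recovered
Reagents that add atoms: none
Why: Rh2(OAc)4 releases N2 from 5 and the electrophilic rhodium carbene is captured by the ring oxygen of 3 to give the oxonium ylide 6, which forms O2–C3. The O–C1 acetal bond of 6, weakened by the isopropoxy lone pair and by the 5-methoxy group para to the acetal-bearing ring carbon, ionises to the tethered oxocarbenium–enolate zwitterion 7, and attack of the enolate carbon on the oxocarbenium carbon forms C3–C4 and completes a formal [1,2]-Stevens shift of the acetal carbon from oxygen to the carbene carbon. The closest known reaction type is the one-carbon ring enlargement of 2-aryl-1,3-dioxolanes to 1,4-dioxanes by diazocarbonyl compounds under copper or rhodium catalysis, in which the acetal carbon likewise migrates; there the two acetal oxygens are equivalent, whereas here they are not. The six-membered ring closes by a 6-(enolexo)-exo-trig attack of C3 on C4, which expands the five-membered ring by one carbon. C3 and C4 are set without control, since recombination of the open ion pair has no strong facial bias, so 8 is expected as a racemic cis/trans mixture; this is harmless because both centres become sp2 in step 5. The step needs ylide formation at the ring oxygen and not at the exocyclic one, and migration of the acetal carbon and not of the benzylic CH2: the isopropyl group makes the exocyclic oxygen a hindered di-secondary ether while the ring oxygen is tied back in a flat five-membered ring, and heterolysis of the acetal C–O bond is far easier than cleavage of the benzylic one. Slow addition of 5 to an excess of 3 should suppress carbene dimerisation, and the five-membered ylide that the ortho-methoxy group of 5 can form has only a methyl group to migrate and should revert to the carbene.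

Step 5
Reactants: 8 (2,4-dimethoxyphenyl)[6,7-dimethoxy-4-(propan-2-yloxy)-3,4-dihydro-1H-isochromen-3-yl]methanone
Product: 9 (2,4-dimethoxyphenyl)(6,7-dimethoxy-1H-isochromen-3-yl)methanone (target)
Conditions: DBU (2 equiv), toluene, 80 °C, under argon
Reagents that add atoms: none
Why: E1cB β-elimination of isopropanol from a β-alkoxy ketone: C3–H is acidified by the ketone, the benzylic C4–O bond is loosened by the 7-methoxy group para to C4a, and the product gains conjugation with ring A; both diastereomers converge and no stereocentre remains.

## Compound list

1 | 5,6-dimethoxyisobenzofuran-1(3H)-one (5,6-dimethoxyphthalide) | COc1cc2c(cc1OC)C(=O)OC2 | starting material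
2 | 5,6-dimethoxy-1,3-dihydroisobenzofuran-1-ol (racemic) | COc1cc2c(cc1OC)C(O)OC2 | intermediate
3 | 5,6-dimethoxy-1-(propan-2-yloxy)-1,3-dihydroisobenzofuran (racemic) | COc1cc2c(cc1OC)C(OC(C)C)OC2 | intermediate
4 | 2,4-dimethoxybenzoyl chloride | COc1ccc(C(=O)Cl)c(OC)c1 | starting material
5 | 2-diazo-1-(2,4-dimethoxyphenyl)ethan-1-one | COc1ccc(C(=O)C=[N+]=[N-])c(OC)c1 | intermediate
6 | ring-oxygen oxonium ylide of 3 and the carbene from 5 (not isolated; drawn metal-free) | COc1cc2c(cc1OC)C(OC(C)C)[O+]([CH-]C(=O)c1ccc(OC)cc1OC)C2 | intermediate
7 | ring-opened oxocarbenium enolate zwitterion (not isolated; drawn metal-free, enolate geometry undefined) | COc1cc(COC=C([O-])c2ccc(OC)cc2OC)c(C=[O+]C(C)C)cc1OC | intermediate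
8 | (2,4-dimethoxyphenyl)[6,7-dimethoxy-4-(propan-2-yloxy)-3,4-dihydro-1H-isochromen-3-yl]methanone (racemic cis/trans mixture) | COc1ccc(C(=O)C2OCc3cc(OC)c(OC)cc3C2OC(C)C)c(OC)c1 | intermediate
9 | (2,4-dimethoxyphenyl)(6,7-dimethoxy-1H-isochromen-3-yl)methanone | COc1ccc(C(=O)C2=Cc3cc(OC)c(OC)cc3CO2)c(OC)c1 | target

## Step count and risks

Total step count: 5. Longest linear sequence: 4 steps (steps 1, 2, 4, 5, from 1 to 9); step 3 is the one-step branch to 5.

**Step 4 (key step).** The likeliest failures are:
- capture of the carbene at the exocyclic isopropoxy oxygen, which would lead to insertion without ring expansion;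
- intramolecular capture by the ortho-methoxy group of the diazoketone;
- carbene dimerisation;
- ionisation of the acetal by the weakly Lewis-acidic catalyst.

All of these stem from an acceptor-only carbene that discriminates poorly between nucleophiles. The fallback sets out from 1 and 5 and returns to the route at 9. It replaces the ether-oxygen ylide by capture at a hydroxyl group, the fastest trap for a rhodium carbene, and closes the ring by aldol condensation instead of ring expansion. Lactone 1 would be reduced fully with LiAlH4 in THF to the symmetric diol (4,5-dimethoxy-1,2-phenylene)dimethanol F1. Rh2(OAc)4-catalysed O–H insertion of 5 into an excess of this diol would give the mono-ether 1-(2,4-dimethoxyphenyl)-2-{[2-(hydroxymethyl)-4,5-dimethoxybenzyl]oxy}ethan-1-one F2. MnO2 in CH2Cl2 would oxidise the remaining benzylic alcohol to 2-{[2-(2,4-dimethoxyphenyl)-2-oxoethoxy]methyl}-4,5-dimethoxybenzaldehyde F3. Intramolecular aldol condensation (piperidine, AcOH, toluene, reflux) would then form C3–C4 and dehydrate directly to 9.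

**Step 3.** The likeliest failure is sluggish acylation of the weakly nucleophilic silyl diazoalkane by a donor-deactivated, ortho-substituted aroyl chloride, together with protonation and loss of nitrogen from the product if HCl is liberated. The fallback sets out from 4 and returns at 5, and replaces acylation of a diazoalkane by diazo transfer to a ketone. Compound 4 would be methylated with Me2CuLi (Et2O, −78 °C) to 1-(2,4-dimethoxyphenyl)ethan-1-one F4. Its lithium enolate (LiN(SiMe3)2, THF, −78 °C) would be trifluoroacetylated with 2,2,2-trifluoroethyl trifluoroacetate to 1-(2,4-dimethoxyphenyl)-4,4,4-trifluorobutane-1,3-dione F5. Detrifluoroacetylative diazo transfer with methanesulfonyl azide, Et3N and water in MeCN would deliver 5.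

**Step 5.** The likeliest failure is slow expulsion of a secondary alkoxide in the E1cB step, with base-promoted air oxidation at the C1 methylene during prolonged heating. The fallback sets out from 8 and returns at 9, and changes the elimination from a carbanion to a cation pathway. Soft enolisation of 8 with Me3SiOTf and Et3N (CH2Cl2, 0 °C) would give the silyl enol ether [(2,4-dimethoxyphenyl){6,7-dimethoxy-4-(propan-2-yloxy)-1,4-dihydro-3H-isochromen-3-ylidene}methoxy]trimethylsilane F6. A catalytic amount of Me3SiOTf would then ionise the allylic, benzylic C4–O bond, and loss of the silyl group from the resulting silyloxy-stabilised cation would give 9 under non-aqueous, non-basic conditions.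

## Further compounds

F1 | step 4 | (4,5-dimethoxy-1,2-phenylene)dimethanol | COc1cc(CO)c(CO)cc1OC
F2 | step 4 | 1-(2,4-dimethoxyphenyl)-2-{[2-(hydroxymethyl)-4,5-dimethoxybenzyl]oxy}ethan-1-one | COc1ccc(C(=O)COCc2cc(OC)c(OC)cc2CO)c(OC)c1
F3 | step 4 | 2-{[2-(2,4-dimethoxyphenyl)-2-oxoethoxy]methyl}-4,5-dimethoxybenzaldehyde | COc1ccc(C(=O)COCc2cc(OC)c(OC)cc2C=O)c(OC)c1
F4 | step 3 | 1-(2,4-dimethoxyphenyl)ethan-1-one | CC(=O)c1ccc(OC)cc1OC
F5 | step 3 | 1-(2,4-dimethoxyphenyl)-4,4,4-trifluorobutane-1,3-dione | COc1ccc(C(=O)CC(=O)C(F)(F)F)c(OC)c1
F6 | step 5 | [(2,4-dimethoxyphenyl){6,7-dimethoxy-4-(propan-2-yloxy)-1,4-dihydro-3H-isochromen-3-ylidene}methoxy]trimethylsilane (racemic, enol ether geometry undefined) | COc1ccc(C(O[Si](C)(C)C)=C2OCc3cc(OC)c(OC)cc3C2OC(C)C)c(OC)c1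
A1 | alternative 1 | (Z)-1-(2,4-dimethoxyphenyl)-3-(4-methoxyfuran-2-yl)-2-(prop-2-yn-1-yloxy)prop-2-en-1-one | COc1ccc(C(=O)/C(OCC#C)=C/c2cc(OC)co2)c(OC)c1
A2 | alternative 1 | (2,4-dimethoxyphenyl)(7-hydroxy-6-methoxy-1H-isochromen-3-yl)methanone | COc1ccc(C(=O)C2=Cc3cc(OC)c(O)cc3CO2)c(OC)c1
A3 | alternative 2 | 4,5-dimethoxy-2-(trimethylsilyl)phenyl trifluoromethanesulfonate | COc1cc(OS(=O)(=O)C(F)(F)F)c(cc1OC)[Si](C)(C)C
A4 | alternative 2 | oxetan-3-one | O=C1COC1
A5 | alternative 2 | 6,7-dimethoxyisochroman-4-one | COc1cc2c(cc1OC)C(=O)COC2
A6 | alternative 2 | 3-(2,4-dimethoxybenzoyl)-6,7-dimethoxyisochroman-4-one (racemic) | COc1ccc(C(=O)C2OCc3cc(OC)c(OC)cc3C2=O)c(OC)c1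
A7 | alternative 3 | 1-(6,7-dimethoxy-1H-isochromen-3-yl)prop-2-yn-1-one | C#CC(=O)C1=Cc2cc(OC)c(OC)cc2CO1
A8 | alternative 3 | 1,3-dimethoxy-1-(trimethylsilyloxy)buta-1,3-diene (ketene acetal geometry undefined) | C=C(OC)C=C(OC)O[Si](C)(C)C
A9 | alternative 3 | (2-hydroxy-4-methoxyphenyl)(6,7-dimethoxy-1H-isochromen-3-yl)methanone | COc1ccc(C(=O)C2=Cc3cc(OC)c(OC)cc3CO2)c(O)c1
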